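The pitfall in this flask is to see nucleophile at half the oak charge and expect half the rate, as if the nucleophile's concentration set the order of the loss.

- oak: electrophile 30 mM; nucleophile 1.8 equiv; buffer base 2 equiv; buffer acid 0.10 equiv; run made earlier
- flask: electrophile 30 mM; nucleophile 0.900 equiv; buffer base 2.00 equiv; buffer acid 0.100 equiv; time 30 h

oak run (percent of the electrophile charged)

| time / h | electrophile / % | target / % |
|---|---|---|
| 1.00 | 94.4 | 3.5 |
| 2.00 | 88.2 | 2.4 |
| 3.00 | 82.2 | 4.9 |
| 4.00 | 77.5 | 7.3 |
| 5.00 | 73.1 | 9.5 |
| 6.00 | 67.9 | 10.4 |

(scatter of a reading: 1 percentage point)

- part of the electrophile that has reacted at 30 h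
- pH of the solution at 30 h

- the analysis behind the earlier runs scatters by 1 percentage point, standard deviation
- what has gone from electrophile into another species counts as reacted, even if it can come back
- the earlier runs do not show the pH; that part of a forecast is a guess

Start with the oak run. Its electrophile falls to 67.9% at 6.00 h, nearly straight on a log scale, so you may write a first-order constant k, minus the log of the fraction left over the time: 0.0645 /h. A second-order law puts this whole loss on the nucleophile. But target stands at just 10.4% at that reading, so take s, the nucleophile share, the part of the lost electrophile that appears as target: as read, 32.4%. I let s scale with the nucleophile charge and the remainder run without it, which is my assumption. With r the ratio of charges, 0.500, the oak-run k becomes k(1 − s + s·r) = 0.0541 /h for this flask, well above half of k.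

That constant treats the nucleophile as steady (pseudo-first-order), so check it. One minus exp(−kt) gives 80.3% at 30 h, and the nucleophile's part of that loss, 19.3%, would by this estimate cost 4.65 mM of 27.0 mM, so on this reckoning I let that objection go. The harder objection stands: the flask runs 5.00 times as long as the readings, and reacted electrophile can come back. So I hold 80.3% as a high figure. The pH these readings do not show.

The forecast, below my figure, says 50% (38% to 72%) and pH 7.5 (5.5 to 9.5), remarking: “The oak run cannot separate first-order from second-order behaviour.”

The flask gives 65.7% reacted at 30 h, at pH 7.71.

    buffer acid ⇌ buffer base + acid, settled at all times (K = 1.60 × 10⁻⁶ M)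
    electrophile + target → side product (k = 0.720 /M/h)
    electrophile + nucleophile → acid + target + leaving group (k = 0.410 /M/h)
    2 electrophile → homo dimer (k = 0.180 /M/h)
    electrophile ⇌ dormant form (K = 1.30, k = 0.0370 /h)
    protonated nucleophile ⇌ nucleophile + acid, settled at all times (K = 5.00 × 10⁻⁸ M)

That is below my 80.3%, and at 30.0 h this flask holds 38.5% as dormant form, more than the 34.3% of electrophile still free. In the neighbour flask with 3.60 equiv of nucleophile, s gives 0.0854 /h and so 92.3% reacted at 30 h; that neighbour flask stands at 83.7%.

(The numbers in the tables come from a simulation from invented constants.)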